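## Analysis of the target

The target is a 3,4-disubstituted γ-butyrolactone (O1, carbonyl C2, C3, C4, C5) of the dibenzylbutyrolactone lignan class. C3 carries, through the methylene C6, a 4-hydroxy-3-methoxyphenyl ring (ring A). C4 carries, through the methylene C7, a 3-hydroxy-4-methoxyphenyl ring (ring B). The two stereocentres are adjacent and both R, so the two arylmethyl groups are trans on the ring. They differ in kind: C3 is alpha to the lactone carbonyl and can be epimerised by base, with trans the more stable arrangement, whereas C4 has no acidifying neighbour and must be set in absolute terms. The sensitive groups are the two free phenols (acidic, easily oxidised), the lactone (opened by nucleophilic base) and the two electron-rich rings (open to electrophilic oxidants and halogenating agents). The difficulty is the near-symmetry: rings A and B differ only in the placing of OH and OMe, so each ring must be sent to its own carbon and the carbonyl must end up at C2, not C5. The strategy rests on C4, a CH bonded to three carbons (C3, C5 and C7): it can be inserted as a one-carbon unit between boron and C5, take C7 by substitution, and keep boron as the handle from which C3 and C2 are grown.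

## Retrosynthetic reasoning

**26 back to 25.** No skeletal bond is cut. Target 26 is traced to its C3 epimer 25, because the boron chemistry that builds C3 delivers the cis arrangement when the same diol is kept on boron. C3 is the one centre that thermodynamics can set, so the forward step only has to equilibrate C3 with base while C4 stays untouched.

**25 back to 23.** The O1–C2 lactone bond and the three benzyl ethers are cut, giving acid 23 (through hydroxy acid 24). The two oxygenated ends are at different oxidation levels (C2 carboxyl, C5 benzyl ether), so the lactone can only close in the required direction. One hydrogenolysis must free both phenols and the C5 hydroxyl, and the γ-hydroxy acid then closes by itself.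

**23 back to 22.** This is an oxidation-level change at C2, from acid to primary alcohol 22. The alcohol is what a carbon–boron bond gives on oxidation.

**22 back to 20 and 2.** The C2–C3 bond is cut. C2 is a single CH2 inserted into the C3–B bond of 20 by the carbenoid from bromochloromethane 2 (through 21). The insertion runs with retention at C3 and the new primary C–B bond is then oxidised.

**20 back to 14, 12 and 18.** The C3–C4 and C3–C6 bonds are cut. C3 comes from dichloromethane 12, inserted into the C4–B bond of 14, and C6 with ring A comes from Grignard reagent 18 (through 19). The diol that controls C4 also controls this cycle, so C3 emerges in the cis-lactone configuration. This is accepted because C3 is corrected at the end.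

**14 back to 7, 12 and 11.** This is the central disconnection: C4–C5 and C4–C7 are cut at once. C4 is the carbon of dichloromethane 12; it is inserted between boron and the benzyloxymethyl carbon of 7 and then takes the ring B benzyl group from Grignard reagent 11. Cutting here sets the one non-epimerisable centre by a bound, C2-symmetric diol and leaves boron on C4 for the next two cycles. Cutting C3–C4 instead would need an enolate or conjugate addition with external asymmetric control.

**7 back to 5 and 6, and 5 back to 1, 2 and 3.** The C5–O bond of 7 comes from benzyl alcohol 6 and chloromethyl boronate 5. Compound 5 comes from borate 1, bromochloromethane 2 and diol 3 (through 4). This puts the chiral diol and the protected C5 oxygen on boron in two operations.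

**11 back to 8, and 18 back to 15.** Each Grignard reagent comes from its benzylic chloride (10, 17), each chloride from its alcohol (9, 16), and each alcohol from its O-benzyl aldehyde (8, 15). The two isomeric rings thus enter as separate, unambiguous building blocks.

## Alternatives that were turned down

**Alternative 1:** Temporary cyclopropane.
- Disconnection: the C3–C4 bond and the lactone ring, with an extra, temporary C3–C7 bond, back to the (Z)-allylic diazoacetate A1.
- Forward key step: A1 is decomposed by Rh2(MEPY)4, dirhodium tetrakis(methyl 2-oxopyrrolidine-5-carboxylate), a chiral carboxamidate of divalent rhodium. The carbene adds to the tethered (Z)-alkene and gives the bicyclic lactone A2, which already holds C4 and ring B. Hydrogenolysis of the benzylic C3–C7 bond would then release C7 as a methylene, and the ring A benzyl group would follow by enolate alkylation.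
- For: the asymmetric step is catalytic, the lactone and C4 form together, and cis-alkenes are the substrates such catalysts differentiate best. The later alkylation should place C6 trans to the C4 substituent under kinetic control, so no equilibration is needed. On step count and on C3 this alternative is as strong as or stronger than the chosen route.
- Against: it needs a geometrically pure (Z)-alkene and a diazo ester. The cyclopropane has two benzylic bonds, C3–C7 and C4–C7, and only cleavage of the first keeps C4 stereogenic. The enantiomeric purity is whatever the catalyst gives, with no diastereomeric handle to improve it.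
- Comparison: the chosen route sets C4 with a covalently bound, recoverable diol, so a stereochemical error would show up as a separable diastereomer. It needs no diazo compound or rhodium, and both rings enter by the same operation.

**Alternative 2:** Directed hydroformylation.
- Disconnection: the C2–C3 and O1–C2 bonds, back to the (R)-homoallylic alcohol A3.
- Forward key step: A3 reacts with synthesis gas under Rh(acac)(CO)2 (monovalent rhodium) and a phosphinite ligand that exchanges reversibly with the hydroxyl. The formyl group is delivered to the alkene carbon nearer the hydroxyl (C3), and the hydroxy aldehyde closes to lactol A4.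
- For: C2 comes from carbon monoxide with full atom economy, and the ring closes in the same step.
- Against: the alkene of A3 is a 1,2-disubstituted styrene. Hydroformylation of aryl alkenes has an intrinsic preference for the benzylic carbon (here C6), so the directing ligand must override an electronic bias on a slow alkene class. C3 is set only by substrate control through a cyclic rhodium alkyl. C4 of A3 still needs its own asymmetric synthesis, so the absolute-configuration problem is moved, not solved. Lactol oxidation and debenzylation follow.
- Comparison: after A3 this alternative is shorter. The chosen route creates C4 itself and has no regiochemical competition, because every carbon is delivered to boron one at a time.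

**Alternative 3:** Formaldehyde allylboration.
- Disconnection: the C4–C5 and O1–C2 bonds, back to the (Z)-2-methoxycarbonyl allylboronate A5 and formaldehyde A6.
- Forward key step: A5 adds to A6 under a chiral binaphthyl phosphoric acid, forming C4–C5, and the alkoxide closes onto the ester to give the α-methylene lactone A7. A ring A aryl nucleophile would then be added in conjugate fashion to the exocyclic methylene.
- For: it is the shortest route, and A7 holds C2 to C5 and C4 after one step.
- Against: C4 is the γ-carbon of the allyl unit, and A6 has no prochiral face. Such acids normally control the chair transition state by telling the aldehyde substituent from hydrogen; here that handle is absent and induction would depend only on the catalyst pocket reading the allyl faces. The ester also lowers the nucleophilicity of the allylboronate, and monomeric A6 is awkward to dose. C3 would then be set by protonation of an enolate, which calls for equilibration much as in the chosen route.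
- Comparison: on step count this alternative is stronger. The chosen route is longer, but the stereochemical mechanism at C4 (diol-directed chloride departure, then inversion) does not depend on the electrophile being prochiral.

Key step: step 6

## Route

Remark: aldehydes 8 and 15 are taken as purchased catalogue compounds. The sense of induction of the (R,R)-diol is taken as the one established for this class of boronic esters.

Step 1
Reactants: 1 triisopropyl borate; 2 bromochloromethane; 3 (1R,2R)-1,2-dicyclohexylethane-1,2-diol
Product: 5 (4R,5R)-2-(chloromethyl)-4,5-dicyclohexyl-1,3,2-dioxaborolane, via diisopropyl (chloromethyl)boronate 4 (not isolated)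
Conditions: 1, 2, n-BuLi, THF, −78 °C → rt; HCl (anhydrous, Et2O), 0 °C; then 3, rt
Reagents that add atoms: none
Why: (Chloromethyl)lithium formed by Br/Li exchange on 2 is trapped by borate 1 as it forms, and acidification gives the chloromethyl boronic diester 4. Transesterification with diol 3 should go to completion because the five-membered dioxaborolane of a hindered 1,2-diol is much more stable than the diisopropyl ester; no stereocentre is formed.

Step 2
Reactants: 5 (4R,5R)-2-(chloromethyl)-4,5-dicyclohexyl-1,3,2-dioxaborolane; 6 benzyl alcohol
Product: 7 (4R,5R)-2-[(benzyloxy)methyl]-4,5-dicyclohexyl-1,3,2-dioxaborolane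
Conditions: 6, n-BuLi, THF, −78 → 0 °C; then 5, DMSO, rt
Reagents that add atoms: none
Why: Lithium benzyloxide adds to boron and the alkoxy group then shifts from boron to carbon with loss of chloride, the usual substitution of an α-halo boronic ester by an alkoxide (1,2-metallate rearrangement); DMSO speeds the shift.

Step 3
Reactants: 8 3-benzyloxy-4-methoxybenzaldehyde
Product: 9 (3-benzyloxy-4-methoxyphenyl)methanol
Conditions: NaBH4, MeOH–THF, 0 °C
Reagents that add atoms: none
Why: Borohydride reduction of an aryl aldehyde; the aryl benzyl and methyl ethers are inert.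

Step 4
Reactants: 9 (3-benzyloxy-4-methoxyphenyl)methanol
Product: 10 2-(benzyloxy)-4-(chloromethyl)-1-methoxybenzene (3-benzyloxy-4-methoxybenzyl chloride)
Conditions: SOCl2, CH2Cl2, 0 °C → rt
Reagents that add atoms: thionyl chloride, O=S(Cl)Cl
Why: Chlorination of an electron-rich benzylic alcohol through its chlorosulfite. The product ionises easily, so it should be kept cold and used without storage.

Step 5
Reactants: 10 2-(benzyloxy)-4-(chloromethyl)-1-methoxybenzene
Product: 11 (3-benzyloxy-4-methoxybenzyl)magnesium chloride (THF solution, titrated)
Conditions: Mg turnings (excess, I2-activated), THF, 0 °C, slow addition at high dilution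
Reagents that add atoms: magnesium, [Mg]
Why: Grignard formation by magnesium insertion into the benzylic C–Cl bond. Slow addition to excess metal at low temperature and dilution should hold back Wurtz coupling, as for other 4-alkoxybenzyl chlorides.

Step 6
Reactants: 7 (4R,5R)-2-[(benzyloxy)methyl]-4,5-dicyclohexyl-1,3,2-dioxaborolane; 12 dichloromethane; 11 (3-benzyloxy-4-methoxybenzyl)magnesium chloride
Product: 14 (4R,5R)-2-[(2S)-1-(benzyloxy)-3-(3-benzyloxy-4-methoxyphenyl)propan-2-yl]-4,5-dicyclohexyl-1,3,2-dioxaborolane, via (1S)-2-benzyloxy-1-chloroethyl boronate 13 (not isolated)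
Conditions: 12, n-BuLi, THF, −100 °C; then 7; ZnCl2 (1.5 equiv), −100 °C → rt, 16 h; then 11 (2.5 equiv), −78 °C → rt
Reagents that add atoms: none
Why: The carbenoid made from 12 adds to the trigonal boron of 7 at −100 °C to give a tetracoordinate ate complex; ZnCl2 then assists the departure of one chloride while the benzyloxymethyl carbon C5 shifts from boron to the carbenoid carbon (1,2-metallate rearrangement), which forms C4–C5 and gives 13. The C2-symmetric dicyclohexylethanediol makes the two chlorides diastereotopic, and with ZnCl2 bridging a ring oxygen and the leaving chloride the (R,R)-diol should expel the chloride that leaves C4 as the (1S) chloride. Grignard reagent 11 then adds to boron to give a second ate complex, and its benzylic carbon C7 migrates anti to the C–Cl bond with inversion at C4, forming C4–C7 and the (2S) centre of 14, which becomes (4R) in the lactone once boron is replaced by C3. The closest known reaction type is the Matteson homologation of chiral diol boronic esters followed by Grignard substitution of the α-chloro boronic ester, a class that includes alkoxymethyl boronic esters. No ring is closed. The one new stereocentre, C4, is controlled by the diol in the first shift and by the stereospecific inversion in the second. The step needs selection between the two chlorides, no epimerisation of 13 by free chloride (ZnCl2 binds it), attack of 11 at boron and not at carbon (the empty boron orbital is the most electrophilic site), and no loss of benzyloxide from the carbon beta to boron (an ether is a poor leaving group from the cold ate complexes). The excess of 11 allows for the part taken up by zinc salts.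

Step 7
Reactants: 15 4-benzyloxy-3-methoxybenzaldehyde
Product: 16 (4-benzyloxy-3-methoxyphenyl)methanol
Conditions: NaBH4, MeOH–THF, 0 °C
Reagents that add atoms: none
Why: Borohydride reduction of an aryl aldehyde, as in step 3.

Step 8
Reactants: 16 (4-benzyloxy-3-methoxyphenyl)methanol
Product: 17 1-(benzyloxy)-4-(chloromethyl)-2-methoxybenzene (4-benzyloxy-3-methoxybenzyl chloride)
Conditions: SOCl2, CH2Cl2, 0 °C → rt
Reagents that add atoms: thionyl chloride, O=S(Cl)Cl
Why: Chlorination through the chlorosulfite, as in step 4. The para-benzyloxy group makes this chloride the more labile of the two, so it should be used at once.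

Step 9
Reactants: 17 1-(benzyloxy)-4-(chloromethyl)-2-methoxybenzene
Product: 18 (4-benzyloxy-3-methoxybenzyl)magnesium chloride (THF solution, titrated)
Conditions: Mg turnings (excess, I2-activated), THF, 0 °C, slow addition at high dilution
Reagents that add atoms: magnesium, [Mg]
Why: Grignard formation as in step 5, with the same precautions against Wurtz coupling.

Step 10
Reactants: 14 (4R,5R)-2-[(2S)-1-(benzyloxy)-3-(3-benzyloxy-4-methoxyphenyl)propan-2-yl]-4,5-dicyclohexyl-1,3,2-dioxaborolane; 12 dichloromethane; 18 (4-benzyloxy-3-methoxybenzyl)magnesium chloride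
Product: 20 (4R,5R)-2-[(2S,3R)-4-(benzyloxy)-3-(3-benzyloxy-4-methoxybenzyl)-1-(4-benzyloxy-3-methoxyphenyl)butan-2-yl]-4,5-dicyclohexyl-1,3,2-dioxaborolane, via (1S)-1-chloroalkyl boronate 19 (not isolated)
Conditions: 12, n-BuLi, THF, −100 °C; then 14; ZnCl2 (2 equiv), −100 °C → rt, 16 h; then 18 (3 equiv), −78 °C → rt
Reagents that add atoms: none
Why: A second Matteson cycle on a secondary alkyl boronic ester: C4 migrates from boron to the carbenoid carbon with retention, forming C3–C4, and the (R,R)-diol again selects the chloride to give (1S)-19. Substitution by 18 with inversion forms C3–C6 and the (2S) boron-bearing carbon of 20. This corresponds to the cis lactone and is accepted because C3 is equilibrated in step 14.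

Step 11
Reactants: 20 (4R,5R)-2-[(2S,3R)-4-(benzyloxy)-3-(3-benzyloxy-4-methoxybenzyl)-1-(4-benzyloxy-3-methoxyphenyl)butan-2-yl]-4,5-dicyclohexyl-1,3,2-dioxaborolane; 2 bromochloromethane
Product: 22 (2S,3R)-4-(benzyloxy)-3-(3-benzyloxy-4-methoxybenzyl)-2-(4-benzyloxy-3-methoxybenzyl)butan-1-ol, via one-carbon homologated boronate 21 (not isolated)
Conditions: 2, n-BuLi, THF, −78 °C → rt; then NaOH (aq), H2O2, 0 °C → rt
Reagents that add atoms: hydrogen peroxide, OO
Why: (Chloromethyl)lithium generated in the presence of 20 adds to boron, and C3 shifts to the CH2 with loss of chloride and retention at C3 (Matteson one-carbon homologation), forming C2–C3. Alkaline peroxide then oxidises the primary C–B bond to the alcohol and frees diol 3 for recovery.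

Step 12
Reactants: 22 (2S,3R)-4-(benzyloxy)-3-(3-benzyloxy-4-methoxybenzyl)-2-(4-benzyloxy-3-methoxybenzyl)butan-1-ol
Product: 23 (2S,3R)-4-(benzyloxy)-3-(3-benzyloxy-4-methoxybenzyl)-2-(4-benzyloxy-3-methoxybenzyl)butanoic acid
Conditions: TEMPO (cat.), PhI(OAc)2, MeCN–CH2Cl2–H2O, rt
Reagents that add atoms: water, O
Why: Oxoammonium oxidation of the primary alcohol to the aldehyde, whose hydrate is oxidised on to the acid. The conditions are near neutral and free of electrophilic halogen, so the benzyl ethers and electron-rich rings should survive, and any leak at C3 through the aldehyde is harmless because C3 is equilibrated at the end.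

Step 13
Reactants: 23 (2S,3R)-4-(benzyloxy)-3-(3-benzyloxy-4-methoxybenzyl)-2-(4-benzyloxy-3-methoxybenzyl)butanoic acid
Product: 25 (3S,4R)-3-(4-hydroxy-3-methoxybenzyl)-4-(3-hydroxy-4-methoxybenzyl)dihydrofuran-2(3H)-one (cis lactone), via deprotected hydroxy acid 24 (not isolated)
Conditions: H2 (1 atm), 10% Pd/C, EtOAc–EtOH, rt; filter; TsOH·H2O (cat.), CH2Cl2, rt
Reagents that add atoms: none
Why: Hydrogenolysis removes the two aryl benzyl ethers and the C5 benzyl ether, and the γ-hydroxy acid lactonises under acid catalysis. Only C2 is a carboxyl, so the ring can only close with the carbonyl next to C3; neither stereocentre is touched.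

Step 14
Reactants: 25 (3S,4R)-3-(4-hydroxy-3-methoxybenzyl)-4-(3-hydroxy-4-methoxybenzyl)dihydrofuran-2(3H)-one
Product: 26 (3R,4R)-3-(4-hydroxy-3-methoxybenzyl)-4-(3-hydroxy-4-methoxybenzyl)dihydrofuran-2(3H)-one (target)
Conditions: DBU (5 equiv), MeCN, 70 °C, argon; then 1 M HCl
Reagents that add atoms: none
Why: Base-mediated epimerisation through the lactone enolate: reversible deprotonation at C3 and reprotonation should lead to the more stable trans isomer, as is usual for cis-2,3-dibenzylbutyrolactones. C4 has no acidic hydrogen and keeps its configuration; excess base covers the two phenols.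

## Compound list

1 | triisopropyl borate | CC(C)OB(OC(C)C)OC(C)C | starting material
2 | bromochloromethane | ClCBr | starting material
3 | (1R,2R)-1,2-dicyclohexylethane-1,2-diol | O[C@H](C1CCCCC1)[C@H](O)C1CCCCC1 | starting material
4 | diisopropyl (chloromethyl)boronate | ClCB(OC(C)C)OC(C)C | intermediate
5 | (4R,5R)-2-(chloromethyl)-4,5-dicyclohexyl-1,3,2-dioxaborolane | ClCB1O[C@H](C2CCCCC2)[C@@H](C2CCCCC2)O1 | intermediate
6 | benzyl alcohol | OCc1ccccc1 | starting material
7 | (4R,5R)-2-[(benzyloxy)methyl]-4,5-dicyclohexyl-1,3,2-dioxaborolane | c1ccccc1COCB1O[C@H](C2CCCCC2)[C@@H](C2CCCCC2)O1 | intermediate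
8 | 3-benzyloxy-4-methoxybenzaldehyde | COc1ccc(C=O)cc1OCc1ccccc1 | starting material
9 | (3-benzyloxy-4-methoxyphenyl)methanol | COc1ccc(CO)cc1OCc1ccccc1 | intermediate
10 | 2-(benzyloxy)-4-(chloromethyl)-1-methoxybenzene | COc1ccc(CCl)cc1OCc1ccccc1 | intermediate
11 | (3-benzyloxy-4-methoxybenzyl)magnesium chloride | COc1ccc(C[Mg]Cl)cc1OCc1ccccc1 | intermediate
12 | dichloromethane | ClCCl | starting material
13 | (4R,5R)-2-[(1S)-2-(benzyloxy)-1-chloroethyl]-4,5-dicyclohexyl-1,3,2-dioxaborolane | Cl[C@H](COCc1ccccc1)B1O[C@H](C2CCCCC2)[C@@H](C2CCCCC2)O1 | intermediate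
14 | (4R,5R)-2-[(2S)-1-(benzyloxy)-3-(3-benzyloxy-4-methoxyphenyl)propan-2-yl]-4,5-dicyclohexyl-1,3,2-dioxaborolane | COc1ccc(C[C@H](B2O[C@H](C3CCCCC3)[C@@H](C3CCCCC3)O2)COCc2ccccc2)cc1OCc1ccccc1 | intermediate
15 | 4-benzyloxy-3-methoxybenzaldehyde | COc1cc(C=O)ccc1OCc1ccccc1 | starting material
16 | (4-benzyloxy-3-methoxyphenyl)methanol | COc1cc(CO)ccc1OCc1ccccc1 | intermediate
17 | 1-(benzyloxy)-4-(chloromethyl)-2-methoxybenzene | COc1cc(CCl)ccc1OCc1ccccc1 | intermediate
18 | (4-benzyloxy-3-methoxybenzyl)magnesium chloride | COc1cc(C[Mg]Cl)ccc1OCc1ccccc1 | intermediate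
19 | (4R,5R)-2-[(1S,2S)-3-(benzyloxy)-2-(3-benzyloxy-4-methoxybenzyl)-1-chloropropyl]-4,5-dicyclohexyl-1,3,2-dioxaborolane | COc1ccc(C[C@@H](COCc2ccccc2)[C@@H](Cl)B2O[C@H](C3CCCCC3)[C@@H](C3CCCCC3)O2)cc1OCc1ccccc1 | intermediate
20 | (4R,5R)-2-[(2S,3R)-4-(benzyloxy)-3-(3-benzyloxy-4-methoxybenzyl)-1-(4-benzyloxy-3-methoxyphenyl)butan-2-yl]-4,5-dicyclohexyl-1,3,2-dioxaborolane | COc1ccc(C[C@@H](COCc2ccccc2)[C@H](Cc2ccc(OCc3ccccc3)c(OC)c2)B2O[C@H](C3CCCCC3)[C@@H](C3CCCCC3)O2)cc1OCc1ccccc1 | intermediate
21 | (4R,5R)-2-[(2S,3R)-4-(benzyloxy)-3-(3-benzyloxy-4-methoxybenzyl)-2-(4-benzyloxy-3-methoxybenzyl)butyl]-4,5-dicyclohexyl-1,3,2-dioxaborolane | COc1ccc(C[C@@H](COCc2ccccc2)[C@H](Cc2ccc(OCc3ccccc3)c(OC)c2)CB2O[C@H](C3CCCCC3)[C@@H](C3CCCCC3)O2)cc1OCc1ccccc1 | intermediate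
22 | (2S,3R)-4-(benzyloxy)-3-(3-benzyloxy-4-methoxybenzyl)-2-(4-benzyloxy-3-methoxybenzyl)butan-1-ol | COc1ccc(C[C@@H](COCc2ccccc2)[C@H](Cc2ccc(OCc3ccccc3)c(OC)c2)CO)cc1OCc1ccccc1 | intermediate
23 | (2S,3R)-4-(benzyloxy)-3-(3-benzyloxy-4-methoxybenzyl)-2-(4-benzyloxy-3-methoxybenzyl)butanoic acid | COc1ccc(C[C@@H](COCc2ccccc2)[C@H](Cc2ccc(OCc3ccccc3)c(OC)c2)C(=O)O)cc1OCc1ccccc1 | intermediate
24 | (2S,3R)-4-hydroxy-2-(4-hydroxy-3-methoxybenzyl)-3-(3-hydroxy-4-methoxybenzyl)butanoic acid | COc1ccc(C[C@@H](CO)[C@H](Cc2ccc(O)c(OC)c2)C(=O)O)cc1O | intermediate
25 | (3S,4R)-3-(4-hydroxy-3-methoxybenzyl)-4-(3-hydroxy-4-methoxybenzyl)dihydrofuran-2(3H)-one | COc1ccc(C[C@H]2COC(=O)[C@H]2Cc2ccc(O)c(OC)c2)cc1O | intermediate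
26 | (3R,4R)-3-(4-hydroxy-3-methoxybenzyl)-4-(3-hydroxy-4-methoxybenzyl)dihydrofuran-2(3H)-one | COc1ccc(C[C@H]2COC(=O)[C@@H]2Cc2ccc(O)c(OC)c2)cc1O | target

## Step count and risk

Total step count: 14. Longest linear sequence: 9 steps (steps 3, 4, 5, 6, 10, 11, 12, 13 and 14, counted from 8).

**Step 6 (key step).** Three processes are most likely to go wrong.
- Uptake of the benzylic Grignard reagent by the zinc salts in the same flask, giving a less nucleophilic benzylzinc species and incomplete substitution.
- Loss of benzyloxide from the carbon beta to boron if the ate complexes or 13 warm in the presence of Lewis acid.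
- Erosion of the C4 configuration by chloride exchange on 13 if the rearrangement mixture stands too long before 11 is added.

Wurtz coupling while 11 is made (step 5) would also lower the effective charge of nucleophile.

Fallback: the same C4–C5 bond is formed by lithiation–borylation, setting out from 7 and coming back at 14.
- Purchased (3-benzyloxy-4-methoxyphenyl)acetic acid F1 is reduced (LiAlH4, THF) to 2-(3-benzyloxy-4-methoxyphenyl)ethanol F2.
- F2 is converted (NaH, N,N-diisopropylcarbamoyl chloride, THF) into 2-(3-benzyloxy-4-methoxyphenyl)ethyl N,N-diisopropylcarbamate F3.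
- Deprotonation with s-BuLi and (+)-sparteine in Et2O at −78 °C removes the pro-R hydrogen and should give the (1R)-lithiated carbamate F4.
- 7 is added, and on warming with MgBr2·OEt2 the benzyloxymethyl group shifts from boron to carbon with loss of the carbamate and inversion, which gives 14.

Here C7 is in place from the start and C4 is fixed by the diamine instead of the diol; neither an α-chloro boronic ester nor a benzylic Grignard reagent is involved.

**Step 10.** The boron of 14 is secondary, branched on both sides and has the C5 benzyloxy group beta to it. The likely failures are slow or incomplete ate-complex formation with a carbenoid that decomposes if warmed, elimination of benzyloxide from the ate complex, and sluggish substitution of the hindered chloride of 19 by the benzylic Grignard reagent.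

Fallback: again lithiation–borylation, setting out from 14 and coming back at 20.
- Purchased (4-benzyloxy-3-methoxyphenyl)acetic acid F5 is reduced (LiAlH4, THF) to 2-(4-benzyloxy-3-methoxyphenyl)ethanol F6.
- F6 is carbamoylated (NaH, N,N-diisopropylcarbamoyl chloride, THF) to 2-(4-benzyloxy-3-methoxyphenyl)ethyl N,N-diisopropylcarbamate F7.
- s-BuLi and (+)-sparteine in Et2O at −78 °C should give the (1R)-lithiated carbamate F8.
- 14 is added, and C4 migrates from boron to the carbenoid carbon with retention at C4 and inversion at C3 (MgBr2·OEt2, warming) to give 20.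

C3–C4 is thus made with C6 already attached and without a chloride to displace.

**Step 11.** Insertion of a CH2 unit into the very hindered C3–B bond may stop at partial conversion, because the carbenoid decomposes faster than it adds, or may insert twice. Oxidation of unreacted 20 would then give a secondary alcohol that has to be separated.

Fallback: C2 is brought in as a vinyl group, setting out from 20 and coming back at 23.
- 20 is treated with vinylmagnesium bromide (THF–DMSO) and then I2 and NaOMe (Zweifel olefination, retention at C3) to give (3R,4R)-5-(benzyloxy)-4-(3-benzyloxy-4-methoxybenzyl)-3-(4-benzyloxy-3-methoxybenzyl)pent-1-ene F9.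
- Oxidative cleavage (OsO4 cat., NaIO4, 2,6-lutidine, dioxane–H2O) gives (2S,3R)-4-(benzyloxy)-3-(3-benzyloxy-4-methoxybenzyl)-2-(4-benzyloxy-3-methoxybenzyl)butanal F10.
- Chlorite oxidation (NaClO2, NaH2PO4, 2-methylbut-2-ene, t-BuOH–H2O) then leads to 23.

**Step 14.** The two phenols take up base before the lactone α-hydrogen does, so enolisation may be slow and the equilibration incomplete. The phenoxides are open to air oxidation, and traces of water with base can open the lactone.

Fallback: the equilibration is moved to a substrate without acidic phenols, setting out from 25 and coming back at 26.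
- 25 is silylated (TBSCl, imidazole, DMF) to (3S,4R)-3-[4-(tert-butyldimethylsilyloxy)-3-methoxybenzyl]-4-[3-(tert-butyldimethylsilyloxy)-4-methoxybenzyl]dihydrofuran-2(3H)-one F11.
- DBU in toluene at 80 °C should equilibrate C3 to the trans isomer (3R,4R)-3-[4-(tert-butyldimethylsilyloxy)-3-methoxybenzyl]-4-[3-(tert-butyldimethylsilyloxy)-4-methoxybenzyl]dihydrofuran-2(3H)-one F12.
- Buffered fluoride (TBAF, AcOH, THF, 0 °C) then returns 26.

## Further compounds

F1 | step 6 | (3-benzyloxy-4-methoxyphenyl)acetic acid | COc1ccc(CC(=O)O)cc1OCc1ccccc1
F2 | step 6 | 2-(3-benzyloxy-4-methoxyphenyl)ethanol | COc1ccc(CCO)cc1OCc1ccccc1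
F3 | step 6 | 2-(3-benzyloxy-4-methoxyphenyl)ethyl N,N-diisopropylcarbamate | COc1ccc(CCOC(=O)N(C(C)C)C(C)C)cc1OCc1ccccc1
F4 | step 6 | (1R)-2-(3-benzyloxy-4-methoxyphenyl)-1-lithioethyl N,N-diisopropylcarbamate | COc1ccc(C[C@@H]([Li])OC(=O)N(C(C)C)C(C)C)cc1OCc1ccccc1
F5 | step 10 | (4-benzyloxy-3-methoxyphenyl)acetic acid | COc1cc(CC(=O)O)ccc1OCc1ccccc1
F6 | step 10 | 2-(4-benzyloxy-3-methoxyphenyl)ethanol | COc1cc(CCO)ccc1OCc1ccccc1
F7 | step 10 | 2-(4-benzyloxy-3-methoxyphenyl)ethyl N,N-diisopropylcarbamate | COc1cc(CCOC(=O)N(C(C)C)C(C)C)ccc1OCc1ccccc1
F8 | step 10 | (1R)-2-(4-benzyloxy-3-methoxyphenyl)-1-lithioethyl N,N-diisopropylcarbamate | COc1cc(C[C@@H]([Li])OC(=O)N(C(C)C)C(C)C)ccc1OCc1ccccc1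
F9 | step 11 | (3R,4R)-5-(benzyloxy)-4-(3-benzyloxy-4-methoxybenzyl)-3-(4-benzyloxy-3-methoxybenzyl)pent-1-ene | COc1ccc(C[C@@H](COCc2ccccc2)[C@H](Cc2ccc(OCc3ccccc3)c(OC)c2)C=C)cc1OCc1ccccc1
F10 | step 11 | (2S,3R)-4-(benzyloxy)-3-(3-benzyloxy-4-methoxybenzyl)-2-(4-benzyloxy-3-methoxybenzyl)butanal | COc1ccc(C[C@@H](COCc2ccccc2)[C@H](Cc2ccc(OCc3ccccc3)c(OC)c2)C=O)cc1OCc1ccccc1
F11 | step 14 | (3S,4R)-3-[4-(tert-butyldimethylsilyloxy)-3-methoxybenzyl]-4-[3-(tert-butyldimethylsilyloxy)-4-methoxybenzyl]dihydrofuran-2(3H)-one | COc1ccc(C[C@H]2COC(=O)[C@H]2Cc2ccc(O[Si](C)(C)C(C)(C)C)c(OC)c2)cc1O[Si](C)(C)C(C)(C)C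
F12 | step 14 | (3R,4R)-3-[4-(tert-butyldimethylsilyloxy)-3-methoxybenzyl]-4-[3-(tert-butyldimethylsilyloxy)-4-methoxybenzyl]dihydrofuran-2(3H)-one | COc1ccc(C[C@H]2COC(=O)[C@@H]2Cc2ccc(O[Si](C)(C)C(C)(C)C)c(OC)c2)cc1O[Si](C)(C)C(C)(C)C
A1 | alternative 1 | (Z)-3-[4-methoxy-3-(triisopropylsilyloxy)phenyl]prop-2-en-1-yl diazoacetate | COc1ccc(/C=C\COC(=O)C=[N+]=[N-])cc1O[Si](C(C)C)(C(C)C)C(C)C
A2 | alternative 1 | 6-endo-[4-methoxy-3-(triisopropylsilyloxy)phenyl]-3-oxabicyclo[3.1.0]hexan-2-one (enantiomer as in the SMILES) | COc1ccc([C@H]3[C@H]2COC(=O)[C@H]23)cc1O[Si](C(C)C)(C(C)C)C(C)C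
A3 | alternative 2 | (R,E)-2-(3-benzyloxy-4-methoxybenzyl)-4-(4-benzyloxy-3-methoxyphenyl)but-3-en-1-ol | COc1ccc(C[C@H](/C=C/c2ccc(OCc3ccccc3)c(OC)c2)CO)cc1OCc1ccccc1
A4 | alternative 2 | (3R,4R)-3-(4-benzyloxy-3-methoxybenzyl)-4-(3-benzyloxy-4-methoxybenzyl)tetrahydrofuran-2-ol (anomeric mixture) | COc1ccc(C[C@H]2COC(O)[C@@H]2Cc2ccc(OCc3ccccc3)c(OC)c2)cc1OCc1ccccc1
A5 | alternative 3 | methyl (Z)-4-(3-benzyloxy-4-methoxyphenyl)-2-[(4,4,5,5-tetramethyl-1,3,2-dioxaborolan-2-yl)methyl]but-2-enoate | COC(=O)/C(CB1OC(C)(C)C(C)(C)O1)=C\Cc1ccc(OC)c(OCc2ccccc2)c1
A6 | alternative 3 | formaldehyde | C=O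
A7 | alternative 3 | (R)-4-(3-benzyloxy-4-methoxybenzyl)-3-methylenedihydrofuran-2(3H)-one | COc1ccc(C[C@H]2COC(=O)C2=C)cc1OCc1ccccc1
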